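## Retrosynthetic overview

1. Target ⇒ tigloylation of an 8α-hydroxy-9-ketone ⇒ Rubottom oxidation of a C8=C9 silyl enol ether.
2. That enol ether and the C7 isopropenyl group are both unmasked from one gem-dimethylcyclopropane (C7–C8–C11) next to the C9 ketone (TMSI opening, then radical dehydroiodination).
3. 1α-OAc and 10α-H ⇒ 1α,10α-epoxy ketone (reductive C10–O cleavage, kinetic protonation) ⇒ Δ1(10)-en-9-one.
4. Ring A with C4 and the quaternary C5 ⇒ C4–C5 bond by a light-driven cobalt-hydride 6-endo radical cycloisomerisation of a 2-(pent-4-enyl) enone.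
5. That enone ⇒ α-alkylation of car-3-en-5-one ⇒ allylic oxidation of (+)-3-carene. Ring B is bought as the carene ring, ring A closes in step 3, the cyclopropane opens in step 7.

Assumption: (+)-3-carene is the (1S,6R) enantiomer; from step 3 on, names use eremophilane numbering (C14 on C5, C15 on C4, C11–C13 on C7), with β = the face of the C14 methyl and α = the other face.

## Route

Step 1
Reactants: 1 ((+)-3-carene)
Product: 2 car-3-en-5-one
Conditions: t-BuOOH (70% aq.), Cr(CO)6 (cat.), MeCN, reflux
Reagents that add atoms: tert-butyl hydroperoxide, CC(C)(C)OO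
Why: Chromium-catalysed allylic C–H oxidation turns the ring CH2 between the alkene CH and the cyclopropane into the carbonyl (the usual main site for 3-carene) and leaves the two cyclopropane stereocentres of 1 untouched.

Step 2
Reactants: 2 (car-3-en-5-one) and 3 (5-bromopent-1-ene)
Product: 5 (1R,6S)-4,7,7-trimethyl-3-(pent-4-en-1-yl)bicyclo[4.1.0]hept-3-en-2-one, via deconjugated alkylation product 4 (not isolated)
Conditions: t-BuOK, t-BuOH/THF, 0 °C; then 3, 50 °C
Reagents that add atoms: none
Why: Classical α-alkylation of a β-methyl enone through its extended dienolate (SN2 on the primary bromide at C10), possible only on this side because the other α-carbon is a cyclopropane CH, after which the base moves the double bond of 4 back into conjugation so that no new stereocentre remains.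

Step 3
Reactants: 5 (2-pentenyl enone)
Product: 6 7αH,8αH-8,11-cycloeremophil-1(10)-en-9-one
Conditions: Co(dmgH)2(py)Cl [C13H19ClCoN5O4] (5 mol%), 4CzIPN (2 mol%), i-Pr2NEt (10 mol%), AcOH (20 mol%), MeCN (0.02 M), 450 nm LEDs, 25 °C
Reagents that add atoms: none
Why: Proposed new method: a visible-light cobalt-hydride radical cycloisomerisation in which photoreduced cobaloxime is protonated by AcOH to a trivalent cobalt hydride that transfers a hydrogen atom to the terminal alkene (Markovnikov MHAT) to give the secondary C4 radical, this nucleophilic radical closes 6-endo (Giese polarity) on the enone β-carbon C5 from the α face away from the endo methyl of the cyclopropane through a chair with the new C15 methyl equatorial (this sets the quaternary C5 and C4 with the two methyls cis), and divalent cobalt then takes a C1 hydrogen from the C10 α-keto radical to give the Δ1(10)-enone and return the hydride, so that the step is a redox-neutral isomerisation in which the cyclopropane keeps the later isopropenyl group hidden from the hydride; the closest known reaction types are iron/silane MHAT reductive Giese cyclisations, cobalt–salen radical cycloisomerisations and photochemical cobaloxime radical Heck-type desaturations.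

Step 4
Reactants: 6 (tricyclic enone)
Product: 7 1α,10α-epoxy-7αH,8αH-8,11-cycloeremophilan-9-one
Conditions: 30% H2O2, NaOH (cat.), MeOH, 0 °C → rt
Reagents that add atoms: hydrogen peroxide, OO
Why: Weitz–Scheffer nucleophilic epoxidation in which the hydroperoxide anion adds to C1 from the α face, opposite the pseudoaxial C14 methyl and the endo methyl of the cyclopropane (as in the 16α,17α-epoxidation of 16-en-20-one steroids), so the oxygen that stays on C1 is α.

Step 5
Reactants: 7 (epoxy ketone)
Product: 8 1α-hydroxy-7αH,8αH,10αH-8,11-cycloeremophilan-9-one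
Conditions: SmI2 (2.2 equiv), THF/MeOH, −90 °C; then pH 7 buffer
Reagents that add atoms: none
Why: Reductive opening of an α,β-epoxy ketone with divalent samarium (Molander conditions) cleaves only the C10–O bond so that the C1 oxygen keeps its α configuration, and the samarium enolate is protonated by MeOH at −90 °C on the α face (axial attack on ring A, the β face being blocked by the axial C14 methyl and the cyclopropane endo methyl) to give the trans-fused 10α-H ketone under kinetic control, the epoxy-ketyl C–O scission being much faster than cyclopropane opening at this temperature.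

Step 6
Reactants: 8 (β-hydroxy ketone)
Product: 9 1α-acetoxy-7αH,8αH,10αH-8,11-cycloeremophilan-9-one
Conditions: Ac2O, pyridine, DMAP (cat.), CH2Cl2, 0 °C
Reagents that add atoms: acetic anhydride, CC(=O)OC(C)=O
Why: DMAP-catalysed acetylation of the unhindered equatorial secondary alcohol at 0 °C, mild enough to leave the epimerisable C10 centre and the β-oxygenated ketone unchanged.

Step 7
Reactants: 9 (acetoxy cyclopropyl ketone)
Product: 11 1α-acetoxy-9-(trimethylsilyloxy)-7αH,10αH-eremophila-8,11-diene, via tertiary iodide silyl enol ether 10 (not isolated)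
Conditions: TMSI (1.1 equiv), CH2Cl2, −40 °C; then MeCN, Et3N (3 equiv), 4CzIPN (2 mol%), Co(dmgH)2(py)Cl (5 mol%), 450 nm LEDs, 25 °C
Reagents that add atoms: iodotrimethylsilane, C[Si](C)(C)I
Why: Homoconjugate ring opening of the cyclopropyl ketone by TMSI breaks the C8–C11 bond (the one aligned with the carbonyl π system and leading to a tertiary iodide) and gives the C8=C9 silyl enol ether regiospecifically without base, after which the known photochemical halogen-atom-transfer/cobaloxime dehydrohalogenation (an α-aminoalkyl radical abstracts iodine and divalent cobalt removes a methyl hydrogen) gives the less substituted alkene, the isopropenyl group, with C7 untouched.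

Step 8
Reactants: 11 (silyl enol ether)
Product: 13 1α-acetoxy-8α-hydroxy-7αH,10αH-eremophil-11-en-9-one, via 8α-trimethylsilyloxy ketone 12 (not isolated)
Conditions: mCPBA (1.05 equiv), CH2Cl2, −40 → 0 °C; then 1 M HCl, THF, 0 °C
Reagents that add atoms: 3-chloroperbenzoic acid, OOC(=O)c1cccc(Cl)c1
Why: Rubottom oxidation in which the electron-rich silyl enol ether reacts far faster than the 1,1-disubstituted alkene and is attacked on the α face, anti to the neighbouring C7 isopropenyl group and the C14 methyl, so that silyl migration to 12 and mild acid hydrolysis give the 8α-hydroxy ketone (trans to isopropenyl) without base and with C10 intact.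

Step 9
Reactants: 13 (α-hydroxy ketone) and 14 (tigloyl chloride)
Product: 15 (1S,4S,5R,7R,8R,10S)-1α-acetoxy-8α-tigloyloxy-7αH,10αH-eremophil-11-en-9-one
Conditions: pyridine, DMAP (cat.), CH2Cl2, 0 °C → rt
Reagents that add atoms: none
Why: DMAP-catalysed acylation of the secondary α-ketol hydroxyl with the (E)-acid chloride forms the tiglate without changing any stereocentre or the alkene geometry.

## Compound list

1 | (+)-3-carene, (1S,6R)-3,7,7-trimethylbicyclo[4.1.0]hept-3-ene | CC1=CC[C@@H]2[C@H](C1)C2(C)C | starting material
2 | car-3-en-5-one, (1R,6S)-4,7,7-trimethylbicyclo[4.1.0]hept-3-en-2-one | CC1=CC(=O)[C@@H]2[C@H](C1)C2(C)C | intermediate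
3 | 5-bromopent-1-ene | C=CCCCBr | starting material
4 | (1R,6S)-4,7,7-trimethyl-3-(pent-4-en-1-yl)bicyclo[4.1.0]hept-4-en-2-one (C3 epimers) | CC1=C[C@H]2[C@@H](C(=O)C1CCCC=C)C2(C)C | intermediate
5 | (1R,6S)-4,7,7-trimethyl-3-(pent-4-en-1-yl)bicyclo[4.1.0]hept-3-en-2-one | CC1=C(CCCC=C)C(=O)[C@@H]2[C@H](C1)C2(C)C | intermediate
6 | 7αH,8αH-8,11-cycloeremophil-1(10)-en-9-one (4β,5β-dimethyl, C11 on the β face) | C[C@H]1CCC=C2C(=O)[C@@H]3[C@H](C[C@]12C)C3(C)C | intermediate
7 | 1α,10α-epoxy-7αH,8αH-8,11-cycloeremophilan-9-one | C[C@H]1CC[C@@H]2O[C@@]23C(=O)[C@@H]4[C@H](C[C@]13C)C4(C)C | intermediate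
8 | 1α-hydroxy-7αH,8αH,10αH-8,11-cycloeremophilan-9-one | C[C@H]1CC[C@H](O)[C@H]2C(=O)[C@@H]3[C@H](C[C@]12C)C3(C)C | intermediate
9 | 1α-acetoxy-7αH,8αH,10αH-8,11-cycloeremophilan-9-one | C[C@H]1CC[C@H](OC(C)=O)[C@H]2C(=O)[C@@H]3[C@H](C[C@]12C)C3(C)C | intermediate
10 | 1α-acetoxy-11-iodo-9-(trimethylsilyloxy)-7αH,10αH-eremophil-8-ene | C[C@H]1CC[C@H](OC(C)=O)[C@H]2C(O[Si](C)(C)C)=C[C@H](C[C@]12C)C(C)(C)I | intermediate
11 | 1α-acetoxy-9-(trimethylsilyloxy)-7αH,10αH-eremophila-8,11-diene | C[C@H]1CC[C@H](OC(C)=O)[C@H]2C(O[Si](C)(C)C)=C[C@H](C[C@]12C)C(C)=C | intermediate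
12 | 1α-acetoxy-8α-(trimethylsilyloxy)-7αH,10αH-eremophil-11-en-9-one | C[C@H]1CC[C@H](OC(C)=O)[C@H]2C(=O)[C@H](O[Si](C)(C)C)[C@H](C[C@]12C)C(C)=C | intermediate
13 | 1α-acetoxy-8α-hydroxy-7αH,10αH-eremophil-11-en-9-one | C[C@H]1CC[C@H](OC(C)=O)[C@H]2C(=O)[C@H](O)[C@H](C[C@]12C)C(C)=C | intermediate
14 | tigloyl chloride, (E)-2-methylbut-2-enoyl chloride | C/C=C(\C)C(=O)Cl | starting material
15 | CNP0138236.1, (1S,4S,5R,7R,8R,10S)-1α-acetoxy-8α-tigloyloxy-7αH,10αH-eremophil-11-en-9-one | C=C(C)[C@H]1C[C@@]2(C)[C@H](C(=O)[C@@H]1OC(=O)/C(C)=C/C)[C@@H](OC(C)=O)CC[C@@H]2C | target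

## Step count and risks

Total steps: 9. Longest linear sequence: 9 steps (1 → 15).

The three steps most likely to fail:

Step 3 (the new cycloisomerisation). The risks are simple reduction of the radical, 5-exo closure, alkene migration without ring closure, and a modest C4 ratio (the equatorial-methyl preference is worth only about 1 kcal/mol). Fallback with known chemistry: setting out from 5, a thermal MHAT reductive Giese cyclisation (Fe(acac)3, PhSiH3, EtOH/ethylene glycol, 60 °C) gives the saturated tricyclic ketone F1 as C10 epimers. This is converted into the C9(10) trimethylsilyl enol ether F2 (TMSOTf, Et3N, CH2Cl2; only C10 can enolise) and dehydrogenated by Saegusa–Ito oxidation (Pd(OAc)2, MeCN), which comes back to the route at 6.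

Step 5 (epoxide opening and C10 protonation). The risks are competing opening of the cyclopropyl ketone by divalent samarium and protonation of the enolate on the β face, which would give the cis-fused 10β-H epimer; that epimer is probably the more stable one, so the trans fusion has to be kept away from base afterwards. Fallback: setting out from 6 and skipping 7, copper-catalysed conjugate borylation (CuCl, NaOt-Bu, DPEphos, B2pin2, MeOH, THF, rt) adds boron to C1 from the α face and the copper enolate is protonated by MeOH, giving the 1α-pinacolboryl ketone F3. Oxidation with NaBO3·4H2O (THF/H2O) replaces boron by hydroxyl with retention and comes back at 8. This avoids the cyclopropane-opening risk but still relies on enolate protonation for C10.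

Step 7 (cyclopropane opening and dehydroiodination). The risks are loss of the trimethylsilyl enol ether under the photochemical conditions and elimination toward C7, which would give the conjugated C7=C11 diene. Fallback: setting out from 10 (made with TMSI as in step 7), excess mCPBA (3 equiv, CH2Cl2, −40 °C → rt) first carries out the Rubottom oxidation to the iodo 8α-silyloxy ketone F4. Its tertiary iodide is then oxidised to the iodosyl compound F5, which undergoes syn elimination toward a methyl group now that no enol ether is left to favour the conjugated isomer. This comes back at 12, which is hydrolysed to 13 as in step 8.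

## Further compounds

F1 | step 3 | 7αH,8αH-8,11-cycloeremophilan-9-one (4β,5β-dimethyl, C10 epimers) | C[C@H]1CCCC2C(=O)[C@@H]3[C@H](C[C@]12C)C3(C)C
F2 | step 3 | 9-(trimethylsilyloxy)-7αH,8αH-8,11-cycloeremophil-9-ene | C[C@H]1CCCC2=C(O[Si](C)(C)C)[C@@H]3[C@H](C[C@]12C)C3(C)C
F3 | step 5 | 1α-(4,4,5,5-tetramethyl-1,3,2-dioxaborolan-2-yl)-7αH,8αH,10αH-8,11-cycloeremophilan-9-one | C[C@H]1CC[C@H](B2OC(C)(C)C(C)(C)O2)[C@H]3C(=O)[C@@H]4[C@H](C[C@]13C)C4(C)C
F4 | step 7 | 1α-acetoxy-11-iodo-8α-(trimethylsilyloxy)-7αH,10αH-eremophilan-9-one | C[C@H]1CC[C@H](OC(C)=O)[C@H]2C(=O)[C@H](O[Si](C)(C)C)[C@H](C[C@]12C)C(C)(C)I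
F5 | step 7 | 1α-acetoxy-11-iodosyl-8α-(trimethylsilyloxy)-7αH,10αH-eremophilan-9-one | C[C@H]1CC[C@H](OC(C)=O)[C@H]2C(=O)[C@H](O[Si](C)(C)C)[C@H](C[C@]12C)C(C)(C)I=O
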